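At early times the flasks hold starting material and no dissolved partner, and the meeting opened on that point.

| setting | west | south-west |
|---|---|---|
| starting material | 0.050 M | 0.050 M |
| gas | 10 mM (held) | 10 mM (held) |
| time | 40 s | 50 s |

    intermediate ⇌ isomer of the product (K1 = 41, k1 = 0.065 s⁻¹)
    intermediate ⇌ target (K2 = 3.0, k2 = 0.13 s⁻¹)
    starting material + partner → intermediate + by-product (k3 = 1.1 L mol⁻¹ s⁻¹)
    partner → decomposed reagent (k4 = 0.0098 s⁻¹)
    partner → decomposition product (k5 = 1.5 × 10⁻⁵ s⁻¹)
    gas ⇌ partner, rate k6*(csat - [partner]) (k6 = 0.53 s⁻¹, csat = 10 mM)

1. which of these there is most of at the end, counted by the starting material in it, west (starting material / target / intermediate / isomer of the product)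
2. which of these there is most of at the end, counted by the starting material in it, south-west (starting material / target / intermediate / isomer of the product)
3. the largest of these amounts at the end, in percent of the starting material charged, west
4. the largest of these amounts at the end, in percent of the starting material charged, south-west

The chair asked how soon the partner arrives. The kineticist answered that transfer from the held gas has a lifetime of 1.89 s, far shorter than either run, so the partner soon stands where supply equals use. At the charge, she said, starting material takes it at 0.0550 s⁻¹ and decay at 0.0098 s⁻¹, against transfer at 0.53 s⁻¹, which puts the level at 8.91 mM.

The process chemist objected that this level must drift as starting material falls. The kineticist replied that the gap to saturation at the charge is 1.09 mM, and took the level as steady.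

Starting material then falls pseudo-first-order. That gives 70.7 s, which she named the working half-life: the logarithm of two over the rate constant of the step from starting material and partner times the steady partner level.

Counting followed. West runs 0.566 working half-lives, which counts out to 67.6% of the starting material; south-west runs 0.707, which counts out to 61.3%.

The chair noted that the reacted part, 32.4% in west and 38.7% in south-west, is smaller than what remains, however it divides. The meeting therefore recorded starting material as the largest amount in both flasks.

The forecast named starting material for west at 68% and starting material for south-west at 62%, holding that “None of these can exceed the remaining starting material”, and its figures stand slightly above the meeting's.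

West ended with starting material in the lead at 68.3%, and south-west with starting material at 61.7%. Both run times, 40 s and 50 s, are shorter than the working half-life of 70.7 s, and the half-life of starting material by its step with the partner reads 70 s in west at 11.1 s. The same flask as west, read at 2.5 min, has passed 2.12 working half-lives, which counts out to 23.0%, and there 21.9% of starting material stands behind isomer of the product at 53.4%.

The numbers come from no measurement; the run is a simulation.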